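**Plan**
- Retrosynthetic cuts: C11–CH3/C11–OAc (back to a C11 ketone), C15–H (back to an α-methylene lactone), the lactone carbonyl C16 (CO inserted between C3–OH and a C15 enol triflate), then the six-membered carbocycle at C1–C14 and C12–C13 ([4+2]), C10–C11 (Stille), C8–C9 with O–C6 ([2,3] shift of an oxonium ylide), C2–C3 (ketyl–acrylate cyclisation).
- Forward order: oxane → O-bridged oxonene/dihydrofuranone bicycle → cyclohexene, the last ring of the carbon skeleton (step 16). The ε-lactone is afterwards only stitched with CO between two groups the cycloaddition has already placed.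
- Enabling feature: the C10 carbonyl of the 11-oxabicyclo[6.2.1]undecenone, whose only enolisable neighbour is C1H2. It turns the dihydrofuran ring into the 2-ethoxy-diene C1=C10–C11(OEt)=C12, open only on the face anti to C3 and the C4–C8 chain, and it puts oxygen on C11 and the acyl carbon C15 para to each other, the two oxidised positions of the target's cyclohexane.
- Stereochemistry: CBS reduction sets the C6 carbinol (a relay centre, erased in the [2,3] shift), which sets C2 (2,6-cis oxane), C3 (equatorial MeMgCl attack) and C9. C1 comes from the diene face, C14 and C10 from base equilibration (stereoconvergent), C15 from hydrogenation anti to C1, C11 from axial MeMgBr attack.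

Key step: step 16

Remark: eunicellane numbering is used throughout (C1–C14 as in 2,9-epoxybicyclo[8.4.0]tetradecane; C15 = lactone α-carbon, C16 = lactone carbonyl, C17 = its methyl); the lactone is treated as an internal ester that is closed after the carbon skeleton is complete.

**Step 1**
Reactants: 1 4-[(tert-butyldimethylsilyl)oxy]butanal; 2 isopropenylmagnesium bromide
Product: 3 rac-6-[(tert-butyldimethylsilyl)oxy]-2-methylhex-1-en-3-ol
Conditions: THF, −78 → 0 °C; aq. NH4Cl
Reagents that add atoms: isopropenylmagnesium bromide (2), C=C(C)[Mg]Br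
Why: Grignard 1,2-addition to the aldehyde gives the racemic allylic alcohol, whose stereocentre is set in step 3.

**Step 2**
Reactants: 3 rac-allylic alcohol
Product: 4 6-[(tert-butyldimethylsilyl)oxy]-2-methylhex-1-en-3-one
Conditions: Dess–Martin periodinane, NaHCO3, CH2Cl2, rt
Reagents that add atoms: none
Why: Buffered Dess–Martin oxidation gives the isopropenyl ketone without isomerising the alkene.

**Step 3**
Reactants: 4 enone
Product: 5 (3S)-6-[(tert-butyldimethylsilyl)oxy]-2-methylhex-1-en-3-ol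
Conditions: (R)-2-methyl-CBS-oxazaborolidine (20 mol %), catecholborane, PhMe, −78 °C
Reagents that add atoms: none
Why: CBS reduction in which the isopropenyl group is the large substituent, so the (R)-catalyst should deliver hydride to give the (S)-carbinol; catecholborane at −78 °C avoids hydroboration and 1,4-reduction.

**Step 4**
Reactants: 5 (S)-allylic alcohol; 6 ethyl propiolate
Product: 7 ethyl (2E)-3-{[(3S)-6-[(tert-butyldimethylsilyl)oxy]-2-methylhex-1-en-3-yl]oxy}prop-2-enoate
Conditions: N-methylmorpholine, CH2Cl2, rt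
Reagents that add atoms: ethyl propiolate (6), C#CC(=O)OCC
Why: Amine-catalysed oxa-Michael addition of the secondary alcohol to the propiolate gives the (E)-β-alkoxyacrylate without touching the carbinol centre.

**Step 5**
Reactants: 7 silyl ether
Product: 8 ethyl (2E)-3-{[(3S)-6-hydroxy-2-methylhex-1-en-3-yl]oxy}prop-2-enoate
Conditions: HF·pyridine, pyridine, THF, 0 °C → rt
Reagents that add atoms: none
Why: Buffered fluoride cleaves the primary silyl ether and leaves the vinylogous carbonate intact.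

**Step 6**
Reactants: 8 primary alcohol
Product: 9 ethyl (2E)-3-{[(3S)-2-methyl-6-oxohex-1-en-3-yl]oxy}prop-2-enoate
Conditions: Dess–Martin periodinane, NaHCO3, CH2Cl2, rt
Reagents that add atoms: none
Why: Mild oxidation to the aldehyde needed as ketyl precursor, with no epimerisable centre next to it.

**Step 7**
Reactants: 9 aldehyde
Product: 10 ethyl 2-[(2S,3R,6S)-3-hydroxy-6-(prop-1-en-2-yl)oxan-2-yl]acetate
Conditions: SmI2, MeOH, THF, 0 °C
Reagents that add atoms: none
Why: Reductive ketyl–olefin cyclisation of a β-alkoxyacrylate: the ketyl adds 6-exo through a chair transition state with the acrylate equatorial and Sm(III) bridging ketyl oxygen and ester, which should set C2 cis to the C6 isopropenyl group and the carbinol trans to the side chain.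

**Step 8**
Reactants: 10 oxan-3-ol
Product: 11 ethyl 2-[(2S,6S)-3-oxo-6-(prop-1-en-2-yl)oxan-2-yl]acetate
Conditions: Dess–Martin periodinane, NaHCO3, CH2Cl2, rt
Reagents that add atoms: none
Why: Neutral oxidation to the oxan-3-one keeps the thermodynamically preferred 2,6-cis (diequatorial) arrangement at the α-carbon C2.

**Step 9**
Reactants: 11 oxan-3-one
Product: 12 ethyl 2-[(2S,3S,6S)-3-hydroxy-3-methyl-6-(prop-1-en-2-yl)oxan-2-yl]acetate
Conditions: MeMgCl, THF, −78 °C; cold aq. NH4Cl
Reagents that add atoms: methylmagnesium chloride, C[Mg]Cl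
Why: Grignard addition to the ketone from the equatorial direction, anti to the ring C2–O bond (Felkin–Anh polar control), should give the axial tertiary alcohol cis to the C2 side chain (C3 of the target), while the ester is untouched at −78 °C and the cold quench forestalls lactonisation.

**Step 10**
Reactants: 12 tertiary alcohol
Product: 13 ethyl 2-[(2S,3S,6S)-3-methyl-6-(prop-1-en-2-yl)-3-[(triethylsilyl)oxy]oxan-2-yl]acetate
Conditions: TESOTf, 2,6-lutidine, CH2Cl2, −78 → 0 °C
Reagents that add atoms: triethylsilyl trifluoromethanesulfonate, CC[Si](CC)(CC)OS(=O)(=O)C(F)(F)F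
Why: Silyl triflate silylates the hindered tertiary alcohol before carbenoid chemistry; TES is chosen so that dilute acid removes it in step 18 together with the enol ether, without fluoride.

**Step 11**
Reactants: 13 ethyl ester
Product: 14 2-[(2S,3S,6S)-3-methyl-6-(prop-1-en-2-yl)-3-[(triethylsilyl)oxy]oxan-2-yl]acetic acid
Conditions: LiOH, THF/MeOH/H2O, rt; then dilute HCl to pH 4 at 0 °C
Reagents that add atoms: lithium hydroxide, [Li+].[OH-]
Why: Ordinary saponification of an unhindered ester; the tertiary TES ether tolerates base and a brief pH 4 work-up.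

**Step 12**
Reactants: 14 carboxylic acid
Product: 16 1-diazo-3-[(2S,3S,6S)-3-methyl-6-(prop-1-en-2-yl)-3-[(triethylsilyl)oxy]oxan-2-yl]propan-2-one, via mixed anhydride 15 (not isolated)
Conditions: i-BuOCOCl, Et3N, Et2O, 0 °C; then CH2N2, Et2O, 0 °C → rt
Reagents that add atoms: diazomethane, C=[N+]=[N-] (isobutyl chloroformate, CC(C)COC(=O)Cl, leaves atoms only in intermediate 15)
Why: C-acylation of diazomethane by the mixed carbonic anhydride (first stage of an Arndt–Eistert sequence) gives the α-diazoketone and does not touch the stereocentres.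

**Step 13**
Reactants: 16 diazoketone
Product: 19 (1S,2S,5Z,8S)-2,6-dimethyl-2-[(triethylsilyl)oxy]-11-oxabicyclo[6.2.1]undec-5-en-9-one, via oxonium ylide 17 (not isolated), via 5E ketone 18 (not isolated)
Conditions: Cu(hfacac)2 (5 mol %), CH2Cl2, reflux; then EtSH, AIBN, PhH, 80 °C
Reagents that add atoms: none
Why: The copper carbenoid is captured by the oxane oxygen and the resulting bicyclic oxonium ylide undergoes a [2,3]-sigmatropic shift through the isopropenyl group, expanding the oxane by three atoms and setting C9 cis to C2 as the bridge requires; reversible thiyl-radical addition then funnels any E-oxonene into the more stable Z isomer.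

**Step 14**
Reactants: 19 bicyclic ketone
Product: 20 (1S,2S,5Z,8S)-2,6-dimethyl-2-[(triethylsilyl)oxy]-11-oxabicyclo[6.2.1]undeca-5,9-dien-9-yl trifluoromethanesulfonate
Conditions: NaHMDS, PhNTf2, THF, −78 °C
Reagents that add atoms: N-phenylbis(trifluoromethanesulfonimide), O=S(=O)(N(c1ccccc1)S(=O)(=O)C(F)(F)F)C(F)(F)F
Why: Enolisation can only go towards C1 (C9 is a bridgehead α-alkoxy methine), and O-triflation gives the C1=C10 enol triflate.

**Step 15**
Reactants: 20 enol triflate; 21 tributyl(1-ethoxyethenyl)stannane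
Product: 22 (1S,2S,5Z,8S)-9-(1-ethoxyethenyl)-2,6-dimethyl-2-[(triethylsilyl)oxy]-11-oxabicyclo[6.2.1]undeca-5,9-diene
Conditions: Pd(PPh3)4, LiCl, THF, 65 °C; base-washed glassware, used crude
Reagents that add atoms: tributyl(1-ethoxyethenyl)stannane (21), CCCC[Sn](CCCC)(CCCC)C(=C)OCC
Why: Stille coupling of the enol triflate with the α-ethoxyvinyl stannane forms the C10–C11 bond and gives the 2-ethoxy-1,3-diene with C11 already at the ketone oxidation level.

**Step 16**
Reactants: 22 2-ethoxy-diene; 23 methyl vinyl ketone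
Product: 25 1-[(1S,2S,3S,6Z,9S,14R)-11-ethoxy-3,7-dimethyl-3-[(triethylsilyl)oxy]-2,9-epoxybicyclo[8.4.0]tetradeca-6,10-dien-14-yl]ethan-1-one, via 14-epi adduct 24 (not isolated)
Conditions: 23 (10 equiv), BHT, PhMe, 110 °C (sealed); excess 23 removed in vacuo; then K2CO3, MeOH, rt
Reagents that add atoms: methyl vinyl ketone (23), CC(=O)C=C
Why: Thermal, concerted but asynchronous normal-demand [4+2] cycloaddition in which the nucleophilic C12 terminus of the diene C1=C10–C11(OEt)=C12 bonds to the β-carbon of the enone and C1 to its α-carbon; the closest known reaction type is the intermolecular Diels–Alder reaction of 2-alkoxy- or 2-silyloxy-1,3-dienes with vinyl ketones. The six-membered carbocycle (C1, C10, C11, C12, C13, C14) is closed in the intermolecular (4+2) annulation mode by forming C1–C14 and C12–C13 together, and the para orientation (C11–OEt and C14–acyl 1,4) follows from the donor on C11. C1 is controlled by the bicycle: the concave face of the dihydrofuran alkene is covered by quaternary C3 and the C4–C8 chain, so the enone should add anti to the C2–C3 bond and leave H1 cis to C3. C14 needs no endo/exo control because it is α to the acetyl group: K2CO3/MeOH should epimerise the endo adduct 24 to the trans (C1–C2/C14–acyl diequatorial) isomer 25, so the mixture converges on one compound. C10 stays an enol-ether carbon and is set later under thermodynamic control, while the enol ether keeps C11 masked and distinct from the C15 ketone. The step therefore has to deliver only facial selectivity at C1 and regioselectivity, and both are secured by the substrate.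

**Step 17**
Reactants: 25 cycloadduct
Product: 26 1-[(1S,2S,3S,6Z,9S,14R)-11-ethoxy-3,7-dimethyl-3-[(triethylsilyl)oxy]-2,9-epoxybicyclo[8.4.0]tetradeca-6,10-dien-14-yl]ethenyl trifluoromethanesulfonate
Conditions: KHMDS, PhNTf2, THF, −78 °C
Reagents that add atoms: N-phenylbis(trifluoromethanesulfonimide), O=S(=O)(N(c1ccccc1)S(=O)(=O)C(F)(F)F)C(F)(F)F
Why: Kinetic deprotonation of the methyl ketone at CH3 (not at the tertiary C14–H) and O-triflation give the 2-triflyloxypropene unit; C11 cannot compete because it is still an enol ether, and C14 is no longer epimerisable afterwards.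

**Step 18**
Reactants: 26 enol triflate
Product: 28 1-[(1S,2S,3S,6Z,9S,10R,14R)-3-hydroxy-3,7-dimethyl-11-oxo-2,9-epoxybicyclo[8.4.0]tetradec-6-en-14-yl]ethenyl trifluoromethanesulfonate, via 10-epi ketone 27 (not isolated)
Conditions: 1 M aq. HCl, THF, 0 °C → rt; then K2CO3, MeOH, rt
Reagents that add atoms: water, O
Why: Dilute acid hydrolyses the enol ether to the C11 ketone and cleaves the tertiary TES ether, and base then equilibrates C10 (α to the new ketone) to the cis-fused H1/H10 arrangement, the less strained fusion of the bridged hydroisobenzofuranone.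

**Step 19**
Reactants: 28 hydroxy enol triflate
Product: 29 α-methylene ε-lactone (C16→O–C3 lactone of 2-[(1S,2S,3S,6Z,9S,10R,14R)-3-hydroxy-3,7-dimethyl-11-oxo-2,9-epoxybicyclo[8.4.0]tetradec-6-en-14-yl]prop-2-enoic acid)
Conditions: Pd(PPh3)4 (10 mol %), CO (1 atm), Et3N, MeCN, 65 °C
Reagents that add atoms: carbon monoxide, [C-]#[O+]
Why: Palladium-catalysed carbonylative lactonisation: oxidative addition into the vinyl triflate, CO insertion and intramolecular capture of the acyl-palladium by the C3 hydroxyl close the seven-membered lactone and bring in C16, with no new stereocentre.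

**Step 20**
Reactants: 29 α-methylene lactone
Product: 30 lactone of (2R)-2-[(1S,2S,3S,6Z,9S,10R,14R)-3-hydroxy-3,7-dimethyl-11-oxo-2,9-epoxybicyclo[8.4.0]tetradec-6-en-14-yl]propanoic acid
Conditions: RhCl(PPh3)3 (10 mol %), H2 (1 atm), PhH/EtOH, rt
Reagents that add atoms: none
Why: Wilkinson hydrogenation reduces the conjugated 1,1-disubstituted alkene and spares the trisubstituted C6=C7 and the ketone; because the trans ring fusions at C1–C14 and C1–C2 fix the C1–C14–C15–C16 torsion, the face of C15 turned towards C1 is covered and H2 should add from the face carrying H14, giving the 15R centre under kinetic control.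

**Step 21**
Reactants: 30 keto lactone
Product: 32 target (CNP0332402.2), via bromomagnesium alkoxide 31 (not isolated)
Conditions: MeMgBr, THF, −78 °C; then Ac2O, DMAP, −78 °C → rt
Reagents that add atoms: methylmagnesium bromide, C[Mg]Br; acetic anhydride, CC(=O)OC(C)=O
Why: The Grignard reagent should add axially to the C11 cyclohexanone from the face of H1/H10, because the equatorial trajectory is blocked by the axial C9 substituent on C10, giving the equatorial (11R) alkoxide, which is acetylated in the flask; at −78 °C the hindered lactone carbonyl and the C15–H are not attacked.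

**Compound list**
1 | 4-[(tert-butyldimethylsilyl)oxy]butanal | O=CCCCO[Si](C)(C)C(C)(C)C | starting material
2 | isopropenylmagnesium bromide | C=C(C)[Mg]Br | starting material
3 | rac-6-[(tert-butyldimethylsilyl)oxy]-2-methylhex-1-en-3-ol | C=C(C)C(O)CCCO[Si](C)(C)C(C)(C)C | intermediate
4 | 6-[(tert-butyldimethylsilyl)oxy]-2-methylhex-1-en-3-one | C=C(C)C(=O)CCCO[Si](C)(C)C(C)(C)C | intermediate
5 | (3S)-6-[(tert-butyldimethylsilyl)oxy]-2-methylhex-1-en-3-ol | C=C(C)[C@@H](O)CCCO[Si](C)(C)C(C)(C)C | intermediate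
6 | ethyl propiolate | C#CC(=O)OCC | starting material
7 | ethyl (2E)-3-{[(3S)-6-[(tert-butyldimethylsilyl)oxy]-2-methylhex-1-en-3-yl]oxy}prop-2-enoate | CC(C)(C)[Si](C)(C)OCCC[C@H](O/C=C/C(=O)OCC)C(C)=C | intermediate
8 | ethyl (2E)-3-{[(3S)-6-hydroxy-2-methylhex-1-en-3-yl]oxy}prop-2-enoate | OCCC[C@H](O/C=C/C(=O)OCC)C(C)=C | intermediate
9 | ethyl (2E)-3-{[(3S)-2-methyl-6-oxohex-1-en-3-yl]oxy}prop-2-enoate | O=CCC[C@H](O/C=C/C(=O)OCC)C(C)=C | intermediate
10 | ethyl 2-[(2S,3R,6S)-3-hydroxy-6-(prop-1-en-2-yl)oxan-2-yl]acetate | CCOC(=O)C[C@@H]1O[C@H](C(C)=C)CC[C@H]1O | intermediate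
11 | ethyl 2-[(2S,6S)-3-oxo-6-(prop-1-en-2-yl)oxan-2-yl]acetate | CCOC(=O)C[C@@H]1O[C@H](C(C)=C)CCC1=O | intermediate
12 | ethyl 2-[(2S,3S,6S)-3-hydroxy-3-methyl-6-(prop-1-en-2-yl)oxan-2-yl]acetate | CCOC(=O)C[C@@H]1O[C@H](C(C)=C)CC[C@]1(C)O | intermediate
13 | ethyl 2-[(2S,3S,6S)-3-methyl-6-(prop-1-en-2-yl)-3-[(triethylsilyl)oxy]oxan-2-yl]acetate | CCOC(=O)C[C@@H]1O[C@H](C(C)=C)CC[C@]1(C)O[Si](CC)(CC)CC | intermediate
14 | 2-[(2S,3S,6S)-3-methyl-6-(prop-1-en-2-yl)-3-[(triethylsilyl)oxy]oxan-2-yl]acetic acid | OC(=O)C[C@@H]1O[C@H](C(C)=C)CC[C@]1(C)O[Si](CC)(CC)CC | intermediate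
15 | isobutyl carbonic mixed anhydride of 14 | CC(C)COC(=O)OC(=O)C[C@@H]1O[C@H](C(C)=C)CC[C@]1(C)O[Si](CC)(CC)CC | intermediate
16 | 1-diazo-3-[(2S,3S,6S)-3-methyl-6-(prop-1-en-2-yl)-3-[(triethylsilyl)oxy]oxan-2-yl]propan-2-one | [N-]=[N+]=CC(=O)C[C@@H]1O[C@H](C(C)=C)CC[C@]1(C)O[Si](CC)(CC)CC | intermediate
17 | bicyclic oxonium ylide (oxane O bonded to C2, C6 and the carbanionic C9 of a fused 3-oxo-tetrahydrofuran ring) | O=C1C[C@@H]2[O+]([CH-]1)[C@H](C(C)=C)CC[C@]2(C)O[Si](CC)(CC)CC | intermediate
18 | (1S,2S,5E,8S)-2,6-dimethyl-2-[(triethylsilyl)oxy]-11-oxabicyclo[6.2.1]undec-5-en-9-one | C1C(=O)[C@@H]2C/C(C)=C/CC[C@](C)(O[Si](CC)(CC)CC)[C@H]1O2 | intermediate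
19 | (1S,2S,5Z,8S)-2,6-dimethyl-2-[(triethylsilyl)oxy]-11-oxabicyclo[6.2.1]undec-5-en-9-one | C1C(=O)[C@@H]2C/C(C)=C\CC[C@](C)(O[Si](CC)(CC)CC)[C@H]1O2 | intermediate
20 | (1S,2S,5Z,8S)-2,6-dimethyl-2-[(triethylsilyl)oxy]-11-oxabicyclo[6.2.1]undeca-5,9-dien-9-yl trifluoromethanesulfonate | C1=C(OS(=O)(=O)C(F)(F)F)[C@@H]2C/C(C)=C\CC[C@](C)(O[Si](CC)(CC)CC)[C@H]1O2 | intermediate
21 | tributyl(1-ethoxyethenyl)stannane | CCCC[Sn](CCCC)(CCCC)C(=C)OCC | starting material
22 | (1S,2S,5Z,8S)-9-(1-ethoxyethenyl)-2,6-dimethyl-2-[(triethylsilyl)oxy]-11-oxabicyclo[6.2.1]undeca-5,9-diene | C1=C(C(=C)OCC)[C@@H]2C/C(C)=C\CC[C@](C)(O[Si](CC)(CC)CC)[C@H]1O2 | intermediate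
23 | methyl vinyl ketone (but-3-en-2-one) | CC(=O)C=C | starting material
24 | 1-[(1S,2S,3S,6Z,9S,14S)-11-ethoxy-3,7-dimethyl-3-[(triethylsilyl)oxy]-2,9-epoxybicyclo[8.4.0]tetradeca-6,10-dien-14-yl]ethan-1-one (14-epimer, acetyl cis to C2) | CCOC1=C2[C@@H]3C/C(C)=C\CC[C@](C)(O[Si](CC)(CC)CC)[C@@H](O3)[C@H]2[C@@H](C(C)=O)CC1 | intermediate
25 | 1-[(1S,2S,3S,6Z,9S,14R)-11-ethoxy-3,7-dimethyl-3-[(triethylsilyl)oxy]-2,9-epoxybicyclo[8.4.0]tetradeca-6,10-dien-14-yl]ethan-1-one | CCOC1=C2[C@@H]3C/C(C)=C\CC[C@](C)(O[Si](CC)(CC)CC)[C@@H](O3)[C@H]2[C@H](C(C)=O)CC1 | intermediate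
26 | 1-[(1S,2S,3S,6Z,9S,14R)-11-ethoxy-3,7-dimethyl-3-[(triethylsilyl)oxy]-2,9-epoxybicyclo[8.4.0]tetradeca-6,10-dien-14-yl]ethenyl trifluoromethanesulfonate | CCOC1=C2[C@@H]3C/C(C)=C\CC[C@](C)(O[Si](CC)(CC)CC)[C@@H](O3)[C@H]2[C@H](C(=C)OS(=O)(=O)C(F)(F)F)CC1 | intermediate
27 | 1-[(1S,2S,3S,6Z,9S,10S,14R)-3-hydroxy-3,7-dimethyl-11-oxo-2,9-epoxybicyclo[8.4.0]tetradec-6-en-14-yl]ethenyl trifluoromethanesulfonate (10-epimer, trans-fused) | O=C1CC[C@@H](C(=C)OS(=O)(=O)C(F)(F)F)[C@H]3[C@H]1[C@@H]1C/C(C)=C\CC[C@](C)(O)[C@H]3O1 | intermediate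
28 | 1-[(1S,2S,3S,6Z,9S,10R,14R)-3-hydroxy-3,7-dimethyl-11-oxo-2,9-epoxybicyclo[8.4.0]tetradec-6-en-14-yl]ethenyl trifluoromethanesulfonate | O=C1CC[C@@H](C(=C)OS(=O)(=O)C(F)(F)F)[C@H]3[C@@H]1[C@@H]1C/C(C)=C\CC[C@](C)(O)[C@H]3O1 | intermediate
29 | C16→O–C3 lactone of 2-[(1S,2S,3S,6Z,9S,10R,14R)-3-hydroxy-3,7-dimethyl-11-oxo-2,9-epoxybicyclo[8.4.0]tetradec-6-en-14-yl]prop-2-enoic acid (α-methylene ε-lactone) | O=C1CC[C@@H]2[C@H]3[C@@H]1[C@@H]1C/C(C)=C\CC[C@](C)(OC(=O)C2=C)[C@H]3O1 | intermediate
30 | C16→O–C3 lactone of (2R)-2-[(1S,2S,3S,6Z,9S,10R,14R)-3-hydroxy-3,7-dimethyl-11-oxo-2,9-epoxybicyclo[8.4.0]tetradec-6-en-14-yl]propanoic acid | O=C1CC[C@@H]2[C@H]3[C@@H]1[C@@H]1C/C(C)=C\CC[C@](C)(OC(=O)[C@@H]2C)[C@H]3O1 | intermediate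
31 | bromomagnesium (11R)-11-alkoxide of the 11-methyl carbinol derived from 30 | Br[Mg]O[C@]1(C)CC[C@@H]2[C@H]3[C@@H]1[C@@H]1C/C(C)=C\CC[C@](C)(OC(=O)[C@@H]2C)[C@H]3O1 | intermediate
32 | CNP0332402.2: C16→O–C3 lactone of (2R)-2-[(1S,2S,3S,6Z,9S,10R,11R,14R)-11-acetoxy-3-hydroxy-3,7,11-trimethyl-2,9-epoxybicyclo[8.4.0]tetradec-6-en-14-yl]propanoic acid | CC(=O)O[C@]1(C)CC[C@@H]2[C@H]3[C@@H]1[C@@H]1C/C(C)=C\CC[C@](C)(OC(=O)[C@@H]2C)[C@H]3O1 | target

**Totals**
Total step count: 21. Longest linear sequence: 21 steps (fully linear from 1).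

**Steps most likely to fail**

Step 19. Capture of the acyl-palladium by the hindered tertiary C3 hydroxyl may be slower than its hydrolysis or reduction, so that the seven-membered ring does not close. The fallback makes the ester bond by acyl activation instead. It sets out from 28: intermolecular methoxycarbonylation (Pd(OAc)2, dppp, CO, MeOH, Et3N, DMF) should give the methyl acrylate F1; Me3SnOH in 1,2-dichloroethane should give the acrylic acid F2 without disturbing C10; Yamaguchi lactonisation (2,4,6-trichlorobenzoyl chloride, Et3N; then DMAP, PhMe, high dilution) onto the C3 hydroxyl returns to the route at 29.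

Step 20. Hydrogen delivery to C15 may not discriminate the two faces of the exocyclic alkene, or rhodium hydride may move the double bond into the ring. The required 15R centre appears to be the kinetic one, so it could not be repaired by base. The fallback replaces substrate control by catalyst control before the lactone exists. It sets out from 28 and passes through the methyl acrylate F1 and the acrylic acid F2 made as above. Asymmetric hydrogenation of the α-substituted acrylic acid with Ru(OAc)2(BINAP) (the BINAP antipode matched to 15R, H2, MeOH) should give the (2R)-propanoic acid F3. Shiina lactonisation (2-methyl-6-nitrobenzoic anhydride, DMAP, rt, to limit epimerisation of the activated acid) returns to the route at 30.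

Step 16. Base equilibration at C14 may stop at a mixture while C11 is still an sp2 enol-ether carbon (half-chair, small equatorial preference), and the acid-labile diene may be lost to hydrolysis or enone polymerisation at 110 °C. The fallback moves the stereochemical funnel to the chair diketone and distinguishes the two ketones by protection. It sets out from 22 and 23: after the same cycloaddition the crude enol ethers are hydrolysed with PPTS in wet acetone (TES retained) and equilibrated with K2CO3/MeOH at C10 and C14 together, to give the diketone F4. The ring ketone is then masked selectively with 1,2-bis(trimethylsilyloxy)ethane and catalytic TMSOTf at −78 °C (a cyclohexanone reacts before the α-branched methyl ketone), giving the dioxolane F5. KHMDS/PhNTf2 at −78 °C gives the enol triflate F6, and 1 M HCl in THF removes the dioxolane and the TES ether and returns to the route at 28.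

**Further compounds**
F1 | step 19 | methyl 2-[(1S,2S,3S,6Z,9S,10R,14R)-3-hydroxy-3,7-dimethyl-11-oxo-2,9-epoxybicyclo[8.4.0]tetradec-6-en-14-yl]prop-2-enoate | O=C1CC[C@@H](C(=C)C(=O)OC)[C@H]3[C@@H]1[C@@H]1C/C(C)=C\CC[C@](C)(O)[C@H]3O1
F2 | step 19 | 2-[(1S,2S,3S,6Z,9S,10R,14R)-3-hydroxy-3,7-dimethyl-11-oxo-2,9-epoxybicyclo[8.4.0]tetradec-6-en-14-yl]prop-2-enoic acid | O=C1CC[C@@H](C(=C)C(=O)O)[C@H]3[C@@H]1[C@@H]1C/C(C)=C\CC[C@](C)(O)[C@H]3O1
F3 | step 20 | (2R)-2-[(1S,2S,3S,6Z,9S,10R,14R)-3-hydroxy-3,7-dimethyl-11-oxo-2,9-epoxybicyclo[8.4.0]tetradec-6-en-14-yl]propanoic acid | O=C1CC[C@@H]([C@@H](C)C(=O)O)[C@H]3[C@@H]1[C@@H]1C/C(C)=C\CC[C@](C)(O)[C@H]3O1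
F4 | step 16 | (1S,2S,3S,6Z,9S,10R,14R)-14-acetyl-3,7-dimethyl-3-[(triethylsilyl)oxy]-2,9-epoxybicyclo[8.4.0]tetradec-6-en-11-one | O=C1CC[C@@H](C(C)=O)[C@H]3[C@@H]1[C@@H]1C/C(C)=C\CC[C@](C)(O[Si](CC)(CC)CC)[C@H]3O1
F5 | step 16 | 11,11-ethylenedioxy derivative (C11 1,3-dioxolane) of F4 | C1COC2(O1)CC[C@@H](C(C)=O)[C@H]3[C@@H]2[C@@H]1C/C(C)=C\CC[C@](C)(O[Si](CC)(CC)CC)[C@H]3O1
F6 | step 16 | C15 enol triflate (1-substituted ethenyl trifluoromethanesulfonate) of F5 | C1COC2(O1)CC[C@@H](C(=C)OS(=O)(=O)C(F)(F)F)[C@H]3[C@@H]2[C@@H]1C/C(C)=C\CC[C@](C)(O[Si](CC)(CC)CC)[C@H]3O1
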